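All runs were computed on assumed constants, noise included.

| flask | substrate | temperature | remark | time |
|---|---|---|---|---|
| dawn | 0.35 M | 5 °C | run made earlier |  |
| autumn | 0.55 M | 48 °C | run made earlier |  |
| zeta | 0.25 M | 60 °C |  | 40 min |
| gamma | 0.25 M | 85 °C |  | 40 min |
| delta | 0.25 M | 35 °C |  | 40 min |
| eta | 0.25 M | 10 °C |  | 40 min |

| run | time / min | product / % |
|---|---|---|
| dawn | 60.0 | 0 |
| dawn | 120 | 0.3 |
| dawn | 240 | 0.9 |
| dawn | 360 | 1.7 |
| dawn | 720 | 3.2 |
| autumn | 8.00 | 6.5 |
| autumn | 20.0 | 14.5 |
| autumn | 40.0 | 24.7 |
| autumn | 50.0 | 27.5 |
| autumn | 90.0 | 36.8 |

(standard deviation of a reading: 0.3 percentage points)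

- which flask leads in amount of product, in percent of the substrate charged ("all alike" within 1.5 percentage points) (zeta / gamma / delta / eta / all alike)
- how much product is there at the end, in percent of the substrate charged: zeta
- how much product is there at the end, in percent of the substrate charged: gamma
- how much product is there at the end, in percent of the substrate charged: delta
- how much product is there at the end, in percent of the substrate charged: eta

- for product the crystals are counted in
- as a solid, counted per litre of solution: crystals
- the numbers in the tables scatter by 0.3 percentage points (one standard deviation)
- steps under discussion: substrate <-> intermediate A; crystals <-> product; substrate -> intermediate B; substrate -> product; intermediate B <-> intermediate C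

- Eta was a cold flask, and I set it beside the dawn run, at 5 °C against eta's 10 °C, though dawn was read up to 720 min and eta stopped at 40 min.
- I followed one substrate molecule and gave it a chance p per minute of turning into product, the usual first-order rate constant. So I reckoned the percent of product as p times the time t times the mean share of substrate still present, and I assumed the charge did not matter.
- Dawn rose nearly straight to 3.2% at 720 min, which gave p = 4.44 × 10⁻⁵ /min at its temperature. Autumn's first reading, 6.5% at 8.00 min, gave 0.00813 /min at 48 °C.
- From these two values, which carry the scatter of the readings, I read an activation energy E of 90.0 kJ/mol. That put p in eta at 8.83 × 10⁻⁵ /min, a molecule's chance per minute of becoming product at that temperature, and twice dawn's value.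
- Over eta's 40 min, p times t came to 0.353%, so by my reckoning hardly any substrate in eta went to product. I took the mean share of substrate as whole and committed to that figure, against a scatter of 0.3 percentage points.
- Dawn's last reading stood higher than my figure for eta because, with the charge assumed not to matter, dawn ran 18.0 times as long while the p I read for it was half of the p I reckoned for eta.
- The forecast named gamma as the leader and gave 41% for zeta, 44% for gamma, 7.6% for delta and 0.4% for eta, saying “I assume constant selectivity”.
- The flasks gave 41.0% in zeta, 60.4% in gamma, 7.72% in delta and 0.352% in eta, so gamma led, and eta stood beside my 0.353%.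

    substrate ⇌ intermediate A (K = 1.62, k = 0.0413 /min, Ea = 112 kJ/mol, ΔH = −42.0 kJ/mol)
    crystals ⇌ product, rate k2*(cs2 - [product]) while solid is left; crystals form when [product] > cs2 (solubility = 0.0820 M, k = 0.885 /min)
    substrate → intermediate B (k = 0.0147 /min, Ea = 105 kJ/mol)
    substrate → product (k = 0.0311 /min, Ea = 92.0 kJ/mol)
    intermediate B ⇌ intermediate C (K = 0.470, k = 0.0453 /min, Ea = 104 kJ/mol, ΔH = 4.00 kJ/mol)
    (constants at 60 °C)

- The neighbour was eta's flask kept at 35 °C, with the same 40 min. There my reckoning put p at 0.00196 /min, so p times t came to 7.84%. Substrate in this neighbour ended at 84.1%, which made its mean share between start and end 92.1%, and that brought my reckoning to 7.22%. The neighbour flask held 7.72% of product.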